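The cyclopentane ring is disconnected at C5–C6 and C7–C7a (cyclopenta[c]pyridine numbering), which removes C6/C7 as a propanoyl unit and leaves a 4-methylidene-3-piperidinone. The key step forms both bonds in one flask: thiazolium-catalysed Stetter addition of propanal to the exocyclic enone, released from a Mannich base, makes C5–C6, and aldol condensation of the resulting 1,4-diketone onto the piperidinone carbonyl makes C7=C7a. It exploits the 1,4-relationship of the oxygenated C6 and the ring-fusion carbon C7a. Dehydrogenation to an achiral dienone, CBS reduction and hydroxyl-directed hydrogenation then set the ring stereocentres; Mitsunobu esterification attaches the citronellol-derived acid.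

Key step: step 2

Remark: ring positions follow cyclopenta[c]pyridine numbering (N-2; methyl groups on C-4 and C-7; oxygen on C-6; ring-fusion carbons C-4a and C-7a). Compounds 2, 3, 5, 6 and 7 are racemic; their stereocentres are erased in step 3, and absolute configuration is introduced in step 4.

Step 1
Reactants: 1 tert-butyl 3-oxo-3,6-dihydropyridine-1(2H)-carboxylate
Product: 3 tert-butyl 4-[(dimethylamino)methyl]-3-methyl-5-oxopiperidine-1-carboxylate (racemic diastereomer mixture), via bromomagnesium enolate 2 (not isolated)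
Conditions: MeMgBr, CuBr·SMe2 (10 mol%), THF, −40 °C; then Me2N=CH2+ I−, −40 °C to rt
Reagents that add atoms: methylmagnesium bromide C[Mg]Br; N,N-dimethylmethyleneiminium iodide (Eschenmoser's salt) C[N+](C)=C.[I-]
Why: CuBr·SMe2-catalysed conjugate addition of MeMgBr should give the regiodefined enolate, which is trapped at its carbon by the iminium salt (Mannich reaction); the two new stereocentres are not controlled and are removed in step 3.

Step 2
Reactants: 3 tert-butyl 4-[(dimethylamino)methyl]-3-methyl-5-oxopiperidine-1-carboxylate; 4 propanal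
Product: 7 tert-butyl 4,7-dimethyl-6-oxo-1,3,4,4a,5,6-hexahydro-2H-cyclopenta[c]pyridine-2-carboxylate (racemic diastereomer mixture), via exocyclic enone 5 (not isolated), via 1,4-diketone 6 (not isolated)
Conditions: 3-benzyl-5-(2-hydroxyethyl)-4-methylthiazolium chloride (20 mol%), Et3N, propanal (3 equiv), EtOH, 80 °C, sealed tube; then aq. NaOH added to the same flask, 60 °C
Reagents that add atoms: none
Why: Heating releases exocyclic enone 5 from the Mannich base by loss of dimethylamine, and the thiazol-2-ylidene turns propanal into its Breslow intermediate, which adds to the unsubstituted enone terminus (Stetter reaction) to form C5–C6 and give 1,4-diketone 6. Hydroxide then enolises the ethyl ketone at its methylene (the future C7), which attacks the ring ketone C7a in a 5-(enolexo)-exo-trig aldol addition; dehydration closes the cyclopentenone ring and forms C7=C7a. The closest known reaction type is the Stetter–aldol cyclopentenone annulation of an aldehyde with a vinyl ketone (as in dihydrojasmone syntheses), here with the enone made in situ from a 2-(aminomethyl)cycloalkanone. The only new stereocentre, C4a, arises by enolate protonation and is not controlled, which is harmless because step 3 removes it. The step needs cross-coupling to win over propanal self-acyloin formation, which is reversible and so should funnel into the Stetter product. It also needs regioselective aldol closure, secured because the alternative aldol (C1 methylene onto the side-chain ketone) gives a bridged adduct that cannot dehydrate and reverts.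

Step 3
Reactants: 7 tert-butyl 4,7-dimethyl-6-oxo-1,3,4,4a,5,6-hexahydro-2H-cyclopenta[c]pyridine-2-carboxylate
Product: 8 tert-butyl 4,7-dimethyl-6-oxo-1,3,5,6-tetrahydro-2H-cyclopenta[c]pyridine-2-carboxylate
Conditions: chloranil (1.3 equiv), t-BuOH, reflux
Reagents that add atoms: none
Why: Quinone dehydrogenation of a conjugated enone through its dienol (the enone-to-linear-dienone type) should abstract hydride from the tertiary allylic C4–H and give the achiral, linearly conjugated dienone, erasing both uncontrolled stereocentres.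

Step 4
Reactants: 8 tert-butyl 4,7-dimethyl-6-oxo-1,3,5,6-tetrahydro-2H-cyclopenta[c]pyridine-2-carboxylate
Product: 9 tert-butyl (6R)-6-hydroxy-4,7-dimethyl-1,3,5,6-tetrahydro-2H-cyclopenta[c]pyridine-2-carboxylate
Conditions: (S)-2-methyl-CBS-oxazaborolidine (15 mol%), catecholborane, toluene, −78 °C
Reagents that add atoms: none
Why: Corey–Bakshi–Shibata reduction of a 2-methylcyclopent-2-enone, with the alkenyl flank as the large group and the C5 methylene as the small one, should deliver hydride to one carbonyl face and set C6 as R.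

Step 5
Reactants: 9 tert-butyl (6R)-6-hydroxy-4,7-dimethyl-1,3,5,6-tetrahydro-2H-cyclopenta[c]pyridine-2-carboxylate
Product: 10 tert-butyl (4R,4aS,6R,7R,7aR)-6-hydroxy-4,7-dimethyloctahydro-2H-cyclopenta[c]pyridine-2-carboxylate
Conditions: [Ir(cod)(PCy3)(py)]PF6 (5–10 mol%), H2 (1–4 bar), CH2Cl2, rt
Reagents that add atoms: none
Why: Hydroxyl-directed hydrogenation with the cationic complex [Ir(cod)(PCy3)(py)]PF6 should add hydrogen to both tetrasubstituted alkenes from the face of the C6 hydroxyl (allylic to C7=C7a, homoallylic to C4a=C4), so H-7, H-7a, H-4a and H-4 all end up cis to the hydroxyl and the ring fusion is cis.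

Step 6
Reactants: 10 tert-butyl (4R,4aS,6R,7R,7aR)-6-hydroxy-4,7-dimethyloctahydro-2H-cyclopenta[c]pyridine-2-carboxylate
Product: 12 tert-butyl (4R,4aS,7S,7aR)-4,7-dimethyl-6-oxooctahydro-2H-cyclopenta[c]pyridine-2-carboxylate, via 7-epimeric ketone 11 (not isolated)
Conditions: Dess–Martin periodinane, NaHCO3, CH2Cl2, rt; then K2CO3, MeOH, rt
Reagents that add atoms: none
Why: Dess–Martin oxidation makes C7 epimerisable, and base equilibration should move the C7 methyl to the convex face, trans to the adjacent C7a–C1 bond, the favoured 1,2-trans arrangement on a cyclopentanone.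

Step 7
Reactants: 12 tert-butyl (4R,4aS,7S,7aR)-4,7-dimethyl-6-oxooctahydro-2H-cyclopenta[c]pyridine-2-carboxylate
Product: 13 (4R,4aS,6S,7S,7aR)-2,4,7-trimethyloctahydro-1H-cyclopenta[c]pyridin-6-ol (6-epi-incarvilline)
Conditions: LiAlH4, THF, 0 °C, then reflux
Reagents that add atoms: none
Why: Hydride reduction should attack the ketone from the convex face of the cis-fused bicycle (hydroxyl on the concave face, trans to the C7 methyl, 6S), and the same reagent reduces the tert-butyl carbamate to the N-methyl group.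

Step 8
Reactants: 14 (S)-citronellol
Product: 15 tert-butyl{[(3S)-3,7-dimethyloct-6-en-1-yl]oxy}dimethylsilane
Conditions: TBSCl, imidazole, CH2Cl2, rt
Reagents that add atoms: tert-butyldimethylsilyl chloride CC(C)(C)[Si](C)(C)Cl
Why: Standard silylation of the primary alcohol; the stereocentre is not touched.

Step 9
Reactants: 15 tert-butyl{[(3S)-3,7-dimethyloct-6-en-1-yl]oxy}dimethylsilane
Product: 16 (4S)-6-[(tert-butyldimethylsilyl)oxy]-4-methylhexanal
Conditions: O3, CH2Cl2, −78 °C; then PPh3, −78 °C to rt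
Reagents that add atoms: ozone [O-][O+]=O
Why: Ozonolysis with reductive work-up cleaves the trisubstituted alkene to the aldehyde; the descriptor stays S.

Step 10
Reactants: 16 (4S)-6-[(tert-butyldimethylsilyl)oxy]-4-methylhexanal; 17 ethyl 2-(triphenyl-λ5-phosphanylidene)propanoate
Product: 18 ethyl (2E,6S)-8-[(tert-butyldimethylsilyl)oxy]-2,6-dimethyloct-2-enoate
Conditions: CH2Cl2, rt
Reagents that add atoms: none
Why: Wittig olefination with the stabilised, α-methyl-substituted ylide should give the E-configured trisubstituted enoate under thermodynamic control of the oxaphosphetane.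

Step 11
Reactants: 18 ethyl (2E,6S)-8-[(tert-butyldimethylsilyl)oxy]-2,6-dimethyloct-2-enoate
Product: 19 (2E,6S)-8-[(tert-butyldimethylsilyl)oxy]-2,6-dimethyloct-2-enoic acid
Conditions: LiOH·H2O, THF/MeOH/H2O, rt; then dilute HCl to pH 4
Reagents that add atoms: lithium hydroxide [Li+].[OH-]
Why: Saponification of the ethyl ester; the primary silyl ether and the alkene geometry should survive the mild base.

Step 12
Reactants: 13 (4R,4aS,6S,7S,7aR)-2,4,7-trimethyloctahydro-1H-cyclopenta[c]pyridin-6-ol; 19 (2E,6S)-8-[(tert-butyldimethylsilyl)oxy]-2,6-dimethyloct-2-enoic acid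
Product: 20 (4R,4aS,6R,7S,7aR)-2,4,7-trimethyloctahydro-1H-cyclopenta[c]pyridin-6-yl (2E,6S)-8-[(tert-butyldimethylsilyl)oxy]-2,6-dimethyloct-2-enoate
Conditions: PPh3, DIAD, THF, 0 °C to rt
Reagents that add atoms: none
Why: Mitsunobu esterification displaces the activated concave-face hydroxyl by the carboxylate in an SN2 process, inverting C6 from S to R so that the ester sits cis to the C7 methyl and the ring-fusion hydrogens.

Step 13
Reactants: 20 (4R,4aS,6R,7S,7aR)-2,4,7-trimethyloctahydro-1H-cyclopenta[c]pyridin-6-yl (2E,6S)-8-[(tert-butyldimethylsilyl)oxy]-2,6-dimethyloct-2-enoate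
Product: 21 (4R,4aS,6R,7S,7aR)-2,4,7-trimethyloctahydro-1H-cyclopenta[c]pyridin-6-yl (2E,6S)-8-hydroxy-2,6-dimethyloct-2-enoate (target)
Conditions: HF·pyridine, THF, 0 °C to rt; NaHCO3 work-up
Reagents that add atoms: none
Why: Fluoride cleavage of the primary silyl ether should leave the enoate ester and the tertiary amine untouched.

Compound list
1 | tert-butyl 3-oxo-3,6-dihydropyridine-1(2H)-carboxylate | O=C1C=CCN(C(=O)OC(C)(C)C)C1 | starting material
2 | tert-butyl 5-[(bromomagnesio)oxy]-3-methyl-3,6-dihydropyridine-1(2H)-carboxylate (racemic) | CC1CN(C(=O)OC(C)(C)C)CC(O[Mg]Br)=C1 | intermediate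
3 | tert-butyl 4-[(dimethylamino)methyl]-3-methyl-5-oxopiperidine-1-carboxylate (racemic diastereomer mixture) | CC1CN(C(=O)OC(C)(C)C)CC(=O)C1CN(C)C | intermediate
4 | propanal | CCC=O | starting material
5 | tert-butyl 3-methyl-4-methylidene-5-oxopiperidine-1-carboxylate (racemic) | CC1CN(C(=O)OC(C)(C)C)CC(=O)C1=C | intermediate
6 | tert-butyl 3-methyl-5-oxo-4-(2-oxobutyl)piperidine-1-carboxylate (racemic diastereomer mixture) | CCC(=O)CC1C(C)CN(C(=O)OC(C)(C)C)CC1=O | intermediate
7 | tert-butyl 4,7-dimethyl-6-oxo-1,3,4,4a,5,6-hexahydro-2H-cyclopenta[c]pyridine-2-carboxylate (racemic diastereomer mixture) | CC1=C2CN(C(=O)OC(C)(C)C)CC(C)C2CC1=O | intermediate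
8 | tert-butyl 4,7-dimethyl-6-oxo-1,3,5,6-tetrahydro-2H-cyclopenta[c]pyridine-2-carboxylate | CC1=C2CN(C(=O)OC(C)(C)C)CC(C)=C2CC1=O | intermediate
9 | tert-butyl (6R)-6-hydroxy-4,7-dimethyl-1,3,5,6-tetrahydro-2H-cyclopenta[c]pyridine-2-carboxylate | O[C@@H]1CC2=C(C)CN(C(=O)OC(C)(C)C)CC2=C1C | intermediate
10 | tert-butyl (4R,4aS,6R,7R,7aR)-6-hydroxy-4,7-dimethyloctahydro-2H-cyclopenta[c]pyridine-2-carboxylate | O[C@@H]1C[C@@H]2[C@@H](CN(C(=O)OC(C)(C)C)C[C@@H]2C)[C@H]1C | intermediate
11 | tert-butyl (4R,4aS,7R,7aR)-4,7-dimethyl-6-oxooctahydro-2H-cyclopenta[c]pyridine-2-carboxylate | O=C1C[C@@H]2[C@@H](CN(C(=O)OC(C)(C)C)C[C@@H]2C)[C@H]1C | intermediate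
12 | tert-butyl (4R,4aS,7S,7aR)-4,7-dimethyl-6-oxooctahydro-2H-cyclopenta[c]pyridine-2-carboxylate | O=C1C[C@@H]2[C@@H](CN(C(=O)OC(C)(C)C)C[C@@H]2C)[C@@H]1C | intermediate
13 | (4R,4aS,6S,7S,7aR)-2,4,7-trimethyloctahydro-1H-cyclopenta[c]pyridin-6-ol | O[C@H]1C[C@@H]2[C@@H](CN(C)C[C@@H]2C)[C@@H]1C | intermediate
14 | (S)-citronellol, (3S)-3,7-dimethyloct-6-en-1-ol | CC(C)=CCC[C@H](C)CCO | starting material
15 | tert-butyl{[(3S)-3,7-dimethyloct-6-en-1-yl]oxy}dimethylsilane | CC(C)=CCC[C@H](C)CCO[Si](C)(C)C(C)(C)C | intermediate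
16 | (4S)-6-[(tert-butyldimethylsilyl)oxy]-4-methylhexanal | O=CCC[C@H](C)CCO[Si](C)(C)C(C)(C)C | intermediate
17 | ethyl 2-(triphenyl-λ5-phosphanylidene)propanoate | CCOC(=O)C(C)=P(c1ccccc1)(c1ccccc1)c1ccccc1 | starting material
18 | ethyl (2E,6S)-8-[(tert-butyldimethylsilyl)oxy]-2,6-dimethyloct-2-enoate | CCOC(=O)/C(C)=C/CC[C@H](C)CCO[Si](C)(C)C(C)(C)C | intermediate
19 | (2E,6S)-8-[(tert-butyldimethylsilyl)oxy]-2,6-dimethyloct-2-enoic acid | C/C(=C\CC[C@H](C)CCO[Si](C)(C)C(C)(C)C)C(=O)O | intermediate
20 | (4R,4aS,6R,7S,7aR)-2,4,7-trimethyloctahydro-1H-cyclopenta[c]pyridin-6-yl (2E,6S)-8-[(tert-butyldimethylsilyl)oxy]-2,6-dimethyloct-2-enoate | C/C(=C\CC[C@H](C)CCO[Si](C)(C)C(C)(C)C)C(=O)O[C@@H]1C[C@@H]2[C@@H](CN(C)C[C@@H]2C)[C@@H]1C | intermediate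
21 | (4R,4aS,6R,7S,7aR)-2,4,7-trimethyloctahydro-1H-cyclopenta[c]pyridin-6-yl (2E,6S)-8-hydroxy-2,6-dimethyloct-2-enoate | C/C(=C\CC[C@H](C)CCO)C(=O)O[C@@H]1C[C@@H]2[C@@H](CN(C)C[C@@H]2C)[C@@H]1C | target

Total step count: 13
Longest linear sequence: 9 steps (steps 1 to 7, then 12 and 13); steps 8 to 11 make the acid side chain.

Steps most likely to fail

Step 3. The quinone may fail to abstract hydride from the five-membered dienol, or may oxidise next to nitrogen and over-oxidise the six-membered ring. The fallback sets out from 7: the extended enol is trapped with TBSOTf and Et3N as tert-butyl 6-[(tert-butyldimethylsilyl)oxy]-4,7-dimethyl-1,3,4,5-tetrahydro-2H-cyclopenta[c]pyridine-2-carboxylate F1, and a Saegusa–Ito dehydrosilylation with Pd(OAc)2 in MeCN should then give the dienone, coming back to the route at 8.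

Step 5. The conjugated diene may bind and deactivate the catalyst, the acid-sensitive dienol may lose water, or reduction may stop before the tetrasubstituted ring-fusion alkene. The fallback replaces directed delivery by steric control and sets out from 8. Reduction with the enantiomeric (R)-2-methyl-CBS-oxazaborolidine and catecholborane should give tert-butyl (6S)-6-hydroxy-4,7-dimethyl-1,3,5,6-tetrahydro-2H-cyclopenta[c]pyridine-2-carboxylate F2. Silylation (TBSCl, imidazole) gives tert-butyl (6S)-6-[(tert-butyldimethylsilyl)oxy]-4,7-dimethyl-1,3,5,6-tetrahydro-2H-cyclopenta[c]pyridine-2-carboxylate F3. Hydrogenation over Pd/C (H2, EtOAc) from the face opposite the silyloxy group should give tert-butyl (4R,4aS,6S,7R,7aR)-6-[(tert-butyldimethylsilyl)oxy]-4,7-dimethyloctahydro-2H-cyclopenta[c]pyridine-2-carboxylate F4. TBAF then frees tert-butyl (4R,4aS,6S,7R,7aR)-6-hydroxy-4,7-dimethyloctahydro-2H-cyclopenta[c]pyridine-2-carboxylate F5, and Dess–Martin oxidation comes back to the route at 11, which is epimerised to 12 as in step 6.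

Step 2. The liberated enone may re-add dimethylamine, oligomerise or isomerise to the endocyclic enone before acyl transfer, and propanal may be drained by self-condensation. The fallback builds the 1,4-diketone by a nitroalkene route and sets out from 1. Conjugate addition with silyl trapping (MeMgBr, CuBr·SMe2, TMSCl) gives tert-butyl 3-methyl-5-[(trimethylsilyl)oxy]-3,6-dihydropyridine-1(2H)-carboxylate F6. SnCl4-mediated addition of F6 to 2-nitrobut-1-ene with hydrolytic (Nef-type) work-up should give the diketone, coming back to the route at 6, which aqueous NaOH closes to 7.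

Further compounds
F1 | step 3 | tert-butyl 6-[(tert-butyldimethylsilyl)oxy]-4,7-dimethyl-1,3,4,5-tetrahydro-2H-cyclopenta[c]pyridine-2-carboxylate (racemic) | CC1CN(C(=O)OC(C)(C)C)CC2=C1CC(O[Si](C)(C)C(C)(C)C)=C2C
F2 | step 5 | tert-butyl (6S)-6-hydroxy-4,7-dimethyl-1,3,5,6-tetrahydro-2H-cyclopenta[c]pyridine-2-carboxylate | O[C@H]1CC2=C(C)CN(C(=O)OC(C)(C)C)CC2=C1C
F3 | step 5 | tert-butyl (6S)-6-[(tert-butyldimethylsilyl)oxy]-4,7-dimethyl-1,3,5,6-tetrahydro-2H-cyclopenta[c]pyridine-2-carboxylate | CC(C)(C)[Si](C)(C)O[C@H]1CC2=C(C)CN(C(=O)OC(C)(C)C)CC2=C1C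
F4 | step 5 | tert-butyl (4R,4aS,6S,7R,7aR)-6-[(tert-butyldimethylsilyl)oxy]-4,7-dimethyloctahydro-2H-cyclopenta[c]pyridine-2-carboxylate | CC(C)(C)[Si](C)(C)O[C@H]1C[C@@H]2[C@@H](CN(C(=O)OC(C)(C)C)C[C@@H]2C)[C@H]1C
F5 | step 5 | tert-butyl (4R,4aS,6S,7R,7aR)-6-hydroxy-4,7-dimethyloctahydro-2H-cyclopenta[c]pyridine-2-carboxylate | O[C@H]1C[C@@H]2[C@@H](CN(C(=O)OC(C)(C)C)C[C@@H]2C)[C@H]1C
F6 | step 2 | tert-butyl 3-methyl-5-[(trimethylsilyl)oxy]-3,6-dihydropyridine-1(2H)-carboxylate (racemic) | CC1CN(C(=O)OC(C)(C)C)CC(O[Si](C)(C)C)=C1
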